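A direct plan would protect (4R,6R)-actinol, make its enol triflate and couple it (Sonogashira) with (E)-3-methylpent-2-en-4-yn-1-ol, so that one C15 enyne alcohol A1 serves both end groups.
The κ ring would come from the 5,6-epoxide A2 of the derived diacetate by Lewis acid ring contraction to ynone A3, which would be hydrated to the diketone and turned into phosphonium salt A4.
Ring A would receive its C4 oxygen by allylic oxidation with hexavalent chromium and directed reduction; Wittig reaction with the C10 dialdehyde would give the C25 aldehyde A5, and A4 plus A5 would be joined by a last Wittig reaction.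
Weak point, the epoxidation that sets C5 and C6 of A2: it is undirected, so the quaternary κ stereocentre rests on a modest anti preference plus chromatography, and the BF3 shift that follows must beat several cationic side paths.
Weak point, the oxygenation of C4: it costs about eight ester, silyl and redox operations on the C15 unit that form no carbon–carbon bond.
Weak point, the last carbon–carbon bond formation: a Wittig reaction on the doubly deprotonated diketone salt A4 followed by thermal Z to E isomerisation exposes the most sensitive group of the C40 polyene at the latest stage.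

**Retrosynthetic overview**
1. The κ end group (cyclopentane C1'–C5' with C16', C17', C18' and acyl carbon C6') is (1R)-camphor without C3: camphor C1 = C5', C7 = C1', C4 = C2', C5 = C3', C6 = C4', C2 = C6'. A cytochrome P450 monooxygenase puts the 5-exo hydroxyl (the 3'S oxygen, trans to the future acyl group) on the intact cage; C3 is then cut out (Riley oxidation, Baeyer–Villiger, Barton decarboxylation) to give methyl ketone 8.
2. Ring A is carried from ketoisophorone: its C4 carbonyl becomes the 3-hydroxyl (transfer hydrogenation), and its C1 carbonyl takes up the ethynyl group (C6–C7) and is relayed to C4 by oxidative 1,3-transposition, then reduced anti, giving ethynyl diol 15.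
3. The chain is a C19 iodo Weinreb amide 26 (C10 dialdehyde plus two Horner–Wadsworth–Emmons reactions). It is joined to 15 at C8–C9 (Sonogashira), and the β-diketone is made last at C7'–C8' by enolate acylation with 8.
4. No ring is closed anywhere; both carbocycles come from cyclic starting materials. There is no epoxide rearrangement, no C–H oxidation at C4, and no olefination or isomerisation after the diketone exists; the last two steps run without protecting groups.

Key step: step 1

Assumption: ethyl (2E)-4-(diethoxyphosphoryl)-2-methylbut-2-enoate (21) is taken as a catalogue reagent; it is otherwise one Michaelis–Arbuzov step from ethyl (2E)-4-bromo-2-methylbut-2-enoate.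

Step 1
Reactants: 1 (1R,4R)-(+)-camphor
Product: 2 (1R,4R,5R)-5-exo-hydroxycamphor
Conditions: E. coli whole cells co-expressing cytochrome P450cam (CYP101A1), putidaredoxin, putidaredoxin reductase and a glucose dehydrogenase; D-glucose, air, phosphate buffer pH 7.4, 30 °C
Reagents that add atoms: dioxygen, O=O
Why: Cytochrome P450 monooxygenase C–H hydroxylation, the native reaction of this enzyme on (1R)-camphor: the thiolate-bound oxoiron porphyrin radical cation (iron formally tetravalent) abstracts the 5-exo hydrogen and the carbon radical recombines with the iron-bound hydroxyl (oxygen rebound). No ring is closed; the step turns an unactivated methylene of a commodity terpene into the C3' carbinol of the target. The one new stereocentre (C5 of the bornane, R, exo) is fixed by the active site, where the hydrogen bond of Tyr96 to the C2 carbonyl and the contacts of the gem-dimethyl bridge hold C5 over the iron and offer only its exo C–H bond. The selectivity needed is C5 over C6, C3 and the methyl groups and exo over endo, which no small oxidant delivers on this cage. In the later cyclopentane the 5-exo oxygen is cis to the C1 methyl and trans to the C2 carbon, which is the 3'S,5'R relation of the κ ring, so both stereocentres of this end group are in place after this step.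

Step 2
Reactants: 2 (1R,4R,5R)-5-exo-hydroxycamphor
Product: 4 (1R,4R,5R)-5-exo-acetoxybornane-2,3-dione, via 5-exo-acetoxycamphor 3 (not isolated)
Conditions: Ac2O (solvent), DMAP (2 mol %), rt; then SeO2 (1.5 equiv), 140 °C
Reagents that add atoms: acetic anhydride, CC(=O)OC(C)=O; selenium dioxide, O=[Se]=O
Why: O-Acetylation followed by Riley oxidation should convert the only enolisable methylene (C3) into a carbonyl, while the acetate cannot be lost by β-elimination because enolisation toward bridgehead C4 is forbidden (Bredt), so C1 and C5 are untouched.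

Step 3
Reactants: 4 (1R,4R,5R)-5-exo-acetoxybornane-2,3-dione
Product: 5 (1R,5R,6R)-1,8,8-trimethyl-2,4-dioxo-3-oxabicyclo[3.2.1]octan-6-yl acetate (4-acetoxycamphoric anhydride)
Conditions: mCPBA (1.3 equiv), CH2Cl2, 0 °C to rt
Reagents that add atoms: 3-chloroperoxybenzoic acid, OOC(=O)c1cccc(Cl)c1
Why: Baeyer–Villiger oxidation of a 1,2-diketone inserts oxygen between the two carbonyl carbons, which cuts the C2–C3 bond and gives the bridged anhydride with no change at the stereocentres.

Step 4
Reactants: 5 4-acetoxycamphoric anhydride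
Product: 7 (1R,4S)-4-acetoxy-1,2,2-trimethylcyclopentane-1-carboxylic acid, via Barton ester 6 (not isolated)
Conditions: 1-hydroxypyridine-2(1H)-thione (1.1 equiv), DMAP (5 mol %), CH2Cl2, rt, dark; then t-BuSH (5 equiv), tungsten lamp, rt
Reagents that add atoms: none
Why: Barton reductive decarboxylation, in which the thiohydroxamic acid should open the anhydride at the less hindered carbonyl (on the CH carbon, not on quaternary C1) and the O-acyl thiohydroxamate then fragments in a radical chain to CO2 and a secondary ring radical that takes hydrogen from the thiol, so the former camphor C3 leaves, C4 becomes the C2' methylene and C1 and the acetoxy carbon keep their configuration.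

Step 5
Reactants: 7 (1R,4S)-4-acetoxy-1,2,2-trimethylcyclopentane-1-carboxylic acid
Product: 8 1-[(1R,4S)-4-hydroxy-1,2,2-trimethylcyclopentyl]ethan-1-one
Conditions: MeLi (6 equiv), Et2O/THF, 0 °C to reflux; inverse quench into cold dilute HCl
Reagents that add atoms: methyllithium, [Li]C
Why: Addition of methyllithium to the lithium carboxylate (organolithium ketone synthesis) should give the methyl ketone after hydrolysis of the gem-diolate, and the same reagent removes the acetate, with neither stereocentre involved.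

Step 6
Reactants: 9 ketoisophorone (2,6,6-trimethylcyclohex-2-ene-1,4-dione)
Product: 10 (4S)-4-hydroxy-2,6,6-trimethylcyclohex-2-en-1-one
Conditions: RuCl(p-cymene)[(S,S)-TsDPEN] (0.5 mol %), t-BuOK (2 mol %), i-PrOH, rt
Reagents that add atoms: none
Why: Noyori–Ikariya asymmetric transfer hydrogenation should reduce the less hindered C4 carbonyl (flanked by CH and CH2) and leave the C1 carbonyl between C(Me)= and CMe2, the new carbinol (S) being set by the chiral diamine ligand with the alkene in the role of the aryl group of an aryl ketone.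

Step 7
Reactants: 10 (4S)-4-hydroxy-2,6,6-trimethylcyclohex-2-en-1-one
Product: 11 (4S)-4-[(tert-butyldimethylsilyl)oxy]-2,6,6-trimethylcyclohex-2-en-1-one
Conditions: TBSCl, imidazole, DMF, rt
Reagents that add atoms: tert-butyldimethylsilyl chloride, CC(C)(C)[Si](C)(C)Cl
Why: Imidazole-promoted O-silylation protects the allylic hydroxyl for the Grignard and chromium steps without touching the stereocentre.

Step 8
Reactants: 11 (4S)-4-[(tert-butyldimethylsilyl)oxy]-2,6,6-trimethylcyclohex-2-en-1-one
Product: 12 (4S)-4-[(tert-butyldimethylsilyl)oxy]-1-ethynyl-2,6,6-trimethylcyclohex-2-en-1-ol (both C1 epimers)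
Conditions: HC≡CMgBr (3 equiv), THF, 0 °C to rt; aq. NH4Cl
Reagents that add atoms: ethynylmagnesium bromide, C#C[Mg]Br
Why: 1,2-Addition of the acetylide Grignard reagent to the enone carbonyl forms the C6–C7 bond, and the configuration of the new carbinol does not matter because this carbon becomes sp2 in the next step.

Step 9
Reactants: 12 (4S)-4-[(tert-butyldimethylsilyl)oxy]-1-ethynyl-2,6,6-trimethylcyclohex-2-en-1-ol
Product: 13 (6S)-6-[(tert-butyldimethylsilyl)oxy]-3-ethynyl-2,4,4-trimethylcyclohex-2-en-1-one
Conditions: pyridinium chlorochromate (C5H5NH)[CrO3Cl] (3 equiv), 4 Å molecular sieves, CH2Cl2, rt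
Reagents that add atoms: pyridinium chlorochromate, [O-][Cr](=O)(=O)Cl.c1cc[nH+]cc1
Why: Babler–Dauben oxidative 1,3-transposition, in which the chromate ester of the tertiary allylic alcohol undergoes [3,3] shift to the secondary allylic chromate that is oxidised to the enone, should place the carbonyl on C4 and create the C5=C6 double bond conjugated with the alkyne, leaving C3 untouched in the non-basic medium.

Step 10
Reactants: 13 (6S)-6-[(tert-butyldimethylsilyl)oxy]-3-ethynyl-2,4,4-trimethylcyclohex-2-en-1-one
Product: 14 (6S)-3-ethynyl-6-hydroxy-2,4,4-trimethylcyclohex-2-en-1-one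
Conditions: HF·pyridine, THF, 0 °C to rt
Reagents that add atoms: none
Why: Acidic fluoride desilylation frees the α-hydroxyl without base, so the ketol should neither epimerise at C3 nor enolise to the diosphenol.

Step 11
Reactants: 14 (6S)-3-ethynyl-6-hydroxy-2,4,4-trimethylcyclohex-2-en-1-one
Product: 15 (1S,2S)-4-ethynyl-3,5,5-trimethylcyclohex-3-ene-1,2-diol
Conditions: Me4NBH(OAc)3 (4 equiv), MeCN/AcOH (1:1), −20 to 0 °C
Reagents that add atoms: none
Why: Hydroxyl-directed triacetoxyborohydride reduction (Saksena–Evans type) should deliver hydride from boron bound to O3 onto the same face of the C4 carbonyl, so the new hydroxyl is trans to O3 (4S in carotenoid numbering) and reduction is 1,2 only.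

Step 12
Reactants: 16 but-2-yn-1-ol
Product: 18 (2E)-3-iodobut-2-en-1-ol, via alkenylzirconocene 17 (not isolated)
Conditions: Cp2Zr(H)Cl (2.2 equiv), THF, rt; then I2 (1.1 equiv), 0 °C; dilute HCl work-up
Reagents that add atoms: iodine, II
Why: Hydrozirconation–iodination, in which syn addition of Zr–H should place zirconium on the methyl-bearing carbon distal to the zirconium alkoxide and iodinolysis with retention gives the vinyl iodide with iodine trans to CH2OH, the future 9E geometry.

Step 13
Reactants: 18 (2E)-3-iodobut-2-en-1-ol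
Product: 19 diethyl [(2E)-3-iodobut-2-en-1-yl]phosphonate
Conditions: ZnI2 (1.5 equiv), P(OEt)3 (2 equiv), THF, reflux
Reagents that add atoms: triethyl phosphite, CCOP(OCC)OCC
Why: Zinc iodide-mediated one-flask Michaelis–Arbuzov-type conversion of an allylic alcohol into its phosphonate should leave the vinyl iodide and the alkene geometry alone.

Step 14
Reactants: 20 (2E,4E,6E)-2,7-dimethylocta-2,4,6-trienedial (3 equiv); 21 ethyl (2E)-4-(diethoxyphosphoryl)-2-methylbut-2-enoate
Product: 23 ethyl (2E,4E,6E,8E,10E)-2,6,11-trimethyl-12-oxododeca-2,4,6,8,10-pentaenoate, via sodium phosphonate anion 22 (not isolated)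
Conditions: 21, NaH (1.05 equiv), THF, 0 °C; added slowly to 20 in THF, 0 °C to rt, dark
Reagents that add atoms: none
Why: Horner–Wadsworth–Emmons olefination of one formyl group of the symmetrical dialdehyde (in excess, recovered) by the ester-stabilised allylic phosphonate anion should form C11'=C12' with E geometry.

Step 15
Reactants: 19 diethyl [(2E)-3-iodobut-2-en-1-yl]phosphonate; 23 C15 aldehyde ester
Product: 25 ethyl (2E,4E,6E,8E,10E,12E,14E)-15-iodo-2,6,11-trimethylhexadeca-2,4,6,8,10,12,14-heptaenoate, via lithium phosphonate anion 24 (not isolated)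
Conditions: 19, LiN(SiMe3)2 (1.05 equiv), THF, −78 °C; then 23; −78 to 0 °C, dark
Reagents that add atoms: none
Why: Horner–Wadsworth–Emmons olefination with the allylic phosphonate anion forms C11=C12, for which allylphosphonates should favour E, while the vinyl iodide and the ester stay inert at low temperature.

Step 16
Reactants: 25 C19 iodo ester
Product: 26 (2E,4E,6E,8E,10E,12E,14E)-15-iodo-N-methoxy-N,2,6,11-tetramethylhexadeca-2,4,6,8,10,12,14-heptaenamide
Conditions: MeNHOMe·HCl (3 equiv), AlMe3 (3 equiv), CH2Cl2, 0 °C to rt, dark; dilute HCl work-up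
Reagents that add atoms: N,O-dimethylhydroxylamine hydrochloride, CNOC.Cl
Why: Weinreb aminolysis of the ester by the aluminium amide made in the flask gives the N-methoxy-N-methylamide, an acyl donor that stops after one addition of a carbon nucleophile.

Step 17
Reactants: 15 (1S,2S)-4-ethynyl-3,5,5-trimethylcyclohex-3-ene-1,2-diol; 26 C19 iodo Weinreb amide
Product: 27 (2E,4E,6E,8E,10E,12E,14E)-17-[(3S,4S)-3,4-dihydroxy-2,6,6-trimethylcyclohex-1-en-1-yl]-N-methoxy-N,2,6,11,15-pentamethylheptadeca-2,4,6,8,10,12,14-heptaen-16-ynamide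
Conditions: Pd(PPh3)4 (5 mol %), CuI (10 mol %), Et3N (3 equiv), THF, rt, argon, dark
Reagents that add atoms: none
Why: Sonogashira coupling of the terminal alkyne with the E alkenyl iodide forms the C8–C9 bond with retention of the 9E geometry and should tolerate the free diol and the amide.

Step 18
Reactants: 8 1-[(1R,4S)-4-hydroxy-1,2,2-trimethylcyclopentyl]ethan-1-one (2 equiv); 27 C30 Weinreb amide diol
Product: 29 CNP0114063.1, via dilithium enolate 28 (not isolated)
Conditions: 8, LiN(SiMe3)2 (6.5 equiv), THF, −78 °C; then 27; −78 to 0 °C; AcOH; argon, dark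
Reagents that add atoms: none
Why: Claisen-type acylation of the lithium enolate of the methyl ketone (the only enolisable position of 8) by the Weinreb amide forms C7'–C8' through a chelated tetrahedral adduct that collapses on work-up to the 1,3-diketone, which should rest as the hydrogen-bonded Z enol, the lithium alkoxides of the three hydroxyls being spectators and no stereocentre being affected.

**Compound list**
1 | (1R,4R)-1,7,7-trimethylbicyclo[2.2.1]heptan-2-one, (+)-camphor | CC1(C)[C@@H]2CC[C@@]1(C)C(=O)C2 | starting material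
2 | (1R,4R,5R)-5-hydroxy-1,7,7-trimethylbicyclo[2.2.1]heptan-2-one (5-exo-hydroxycamphor) | CC1(C)[C@@H]2[C@H](O)C[C@@]1(C)C(=O)C2 | intermediate
3 | (1R,4R,5R)-5-exo-acetoxycamphor | CC1(C)[C@@H]2[C@H](OC(C)=O)C[C@@]1(C)C(=O)C2 | intermediate (not isolated)
4 | (1R,4R,5R)-5-exo-acetoxybornane-2,3-dione | CC1(C)[C@@H]2[C@H](OC(C)=O)C[C@@]1(C)C(=O)C2=O | intermediate
5 | (1R,5R,6R)-1,8,8-trimethyl-2,4-dioxo-3-oxabicyclo[3.2.1]octan-6-yl acetate (acetoxy group anti to the anhydride bridge) | CC1(C)[C@@H]2[C@H](OC(C)=O)C[C@@]1(C)C(=O)OC2=O | intermediate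
6 | (1R,3R,4R)-4-acetoxy-1,2,2-trimethyl-3-{[(2-thioxopyridin-1(2H)-yl)oxy]carbonyl}cyclopentane-1-carboxylic acid (Barton ester) | CC1(C)[C@@H](C(=O)On2ccccc2=S)[C@H](OC(C)=O)C[C@@]1(C)C(O)=O | intermediate (not isolated)
7 | (1R,4S)-4-acetoxy-1,2,2-trimethylcyclopentane-1-carboxylic acid | CC1(C)C[C@H](OC(C)=O)C[C@@]1(C)C(O)=O | intermediate
8 | 1-[(1R,4S)-4-hydroxy-1,2,2-trimethylcyclopentyl]ethan-1-one (κ methyl ketone, hydroxyl cis to the C1 methyl) | CC(=O)[C@]1(C)C[C@@H](O)CC1(C)C | intermediate
9 | 2,6,6-trimethylcyclohex-2-ene-1,4-dione (ketoisophorone) | CC1=CC(=O)CC(C)(C)C1=O | starting material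
10 | (4S)-4-hydroxy-2,6,6-trimethylcyclohex-2-en-1-one | CC1=C[C@@H](O)CC(C)(C)C1=O | intermediate
11 | (4S)-4-[(tert-butyldimethylsilyl)oxy]-2,6,6-trimethylcyclohex-2-en-1-one | CC1=C[C@@H](O[Si](C)(C)C(C)(C)C)CC(C)(C)C1=O | intermediate
12 | (4S)-4-[(tert-butyldimethylsilyl)oxy]-1-ethynyl-2,6,6-trimethylcyclohex-2-en-1-ol, both C1 epimers | CC1=C[C@@H](O[Si](C)(C)C(C)(C)C)CC(C)(C)C1(O)C#C | intermediate
13 | (6S)-6-[(tert-butyldimethylsilyl)oxy]-3-ethynyl-2,4,4-trimethylcyclohex-2-en-1-one | CC1=C(C#C)C(C)(C)C[C@H](O[Si](C)(C)C(C)(C)C)C1=O | intermediate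
14 | (6S)-3-ethynyl-6-hydroxy-2,4,4-trimethylcyclohex-2-en-1-one | CC1=C(C#C)C(C)(C)C[C@H](O)C1=O | intermediate
15 | (1S,2S)-4-ethynyl-3,5,5-trimethylcyclohex-3-ene-1,2-diol (trans diol; 3S,4S in carotenoid numbering) | CC1=C(C#C)C(C)(C)C[C@H](O)[C@H]1O | intermediate
16 | but-2-yn-1-ol | CC#CCO | starting material
17 | (E)-alkenylzirconocene chloride of but-2-yn-1-ol, zirconium on C3 trans to the CH2O group, oxygen bound to a second zirconocene chloride | Cl[Zr](C1C=CC=C1)(C1C=CC=C1)/C(C)=C/CO[Zr](Cl)(C1C=CC=C1)C1C=CC=C1 | intermediate (not isolated)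
18 | (2E)-3-iodobut-2-en-1-ol | I/C(C)=C/CO | intermediate
19 | diethyl [(2E)-3-iodobut-2-en-1-yl]phosphonate | I/C(C)=C/CP(=O)(OCC)OCC | intermediate
20 | (2E,4E,6E)-2,7-dimethylocta-2,4,6-trienedial | O=C/C(C)=C/C=C/C=C(C)/C=O | starting material
21 | ethyl (2E)-4-(diethoxyphosphoryl)-2-methylbut-2-enoate | CCOC(=O)/C(C)=C/CP(=O)(OCC)OCC | starting material
22 | sodium salt of the carbanion of 21 | [Na+].CCOC(=O)/C(C)=C/[CH-]P(=O)(OCC)OCC | intermediate (not isolated)
23 | ethyl (2E,4E,6E,8E,10E)-2,6,11-trimethyl-12-oxododeca-2,4,6,8,10-pentaenoate | O=C/C(C)=C/C=C/C=C(C)/C=C/C=C(C)/C(=O)OCC | intermediate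
24 | lithium salt of the carbanion of 19 | [Li+].I/C(C)=C/[CH-]P(=O)(OCC)OCC | intermediate (not isolated)
25 | ethyl (2E,4E,6E,8E,10E,12E,14E)-15-iodo-2,6,11-trimethylhexadeca-2,4,6,8,10,12,14-heptaenoate | I/C(C)=C/C=C/C(C)=C/C=C/C=C(C)/C=C/C=C(C)/C(=O)OCC | intermediate
26 | (2E,4E,6E,8E,10E,12E,14E)-15-iodo-N-methoxy-N,2,6,11-tetramethylhexadeca-2,4,6,8,10,12,14-heptaenamide | I/C(C)=C/C=C/C(C)=C/C=C/C=C(C)/C=C/C=C(C)/C(=O)N(C)OC | intermediate
27 | (2E,4E,6E,8E,10E,12E,14E)-17-[(3S,4S)-3,4-dihydroxy-2,6,6-trimethylcyclohex-1-en-1-yl]-N-methoxy-N,2,6,11,15-pentamethylheptadeca-2,4,6,8,10,12,14-heptaen-16-ynamide | CC1=C(C#C/C(C)=C/C=C/C(C)=C/C=C/C=C(C)/C=C/C=C(C)/C(=O)N(C)OC)C(C)(C)C[C@H](O)[C@H]1O | intermediate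
28 | dilithium alkoxide enolate of 8 | [Li+].[Li+].C=C([O-])[C@]1(C)C[C@@H]([O-])CC1(C)C | intermediate (not isolated)
29 | CNP0114063.1, (3S,4S,3'S,5'R)-3,4,3',8'-tetrahydroxy-7,8-didehydro-β,κ-caroten-6'-one (all-E polyene, Z enol of the 6',8'-diketone) | CC1=C(C#C/C(C)=C/C=C/C(C)=C/C=C/C=C(C)/C=C/C=C(C)/C(O)=C/C(=O)[C@]2(C)C[C@@H](O)CC2(C)C)C(C)(C)C[C@H](O)[C@H]1O | target

**Step count and risks**
Total step count: 18. Longest linear sequence: 8 steps (steps 6 to 11, then 17 and 18).

Steps most likely to fail:

Step 18. The acylation may stay incomplete: the mixture holds three lithium alkoxides and may aggregate, the hindered enolate may add slowly to the α-methyl, polyene-conjugated amide, and excess amide base may degrade the N-methoxy amide. The fallback reverses the order of the two unions. Setting out from 8 and 26, the dilithium enolate of 8 would be acylated by the hydroxyl-free iodo amide 26 to give (2Z,4E,6E,8E,10E,12E,14E,16E)-3-hydroxy-1-[(1R,4S)-4-hydroxy-1,2,2-trimethylcyclopentyl]-17-iodo-4,8,13-trimethyloctadeca-2,4,6,8,10,12,14,16-octaen-1-one F1. F1 would then be coupled with 15 under copper-free Sonogashira conditions (Pd(PPh3)4, pyrrolidine, THF, rt), so that the diketone never meets copper, and the sequence comes back to the route at 29.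

Step 15. The γ-iodoallyl carbanion may lose iodide by α-elimination, and E selectivity at C11=C12 may be incomplete. The fallback spends the iodide before any carbanion is made. Setting out from 15 and 19, Sonogashira coupling would give diethyl {(2E)-5-[(3S,4S)-3,4-dihydroxy-2,6,6-trimethylcyclohex-1-en-1-yl]-3-methylpent-2-en-4-yn-1-yl}phosphonate F2. Horner–Wadsworth–Emmons reaction of its lithium salt (LiN(SiMe3)2, 3.1 equiv to cover the two hydroxyls) with 23 would give the C30 ethyl ester F3, and aminolysis as in step 16 comes back to the route at 27.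

Step 9. Chromate ester formation at the congested tertiary carbinol may be slow, and the ethynyl carbinol may degrade oxidatively or rearrange under the acidic oxidant. The fallback isomerises first and oxidises second. Setting out from 12, catalytic Ph3SiOReO3 (Et2O, −50 to 0 °C) would move the hydroxyl to C4 by [3,3] shift of the perrhenate ester and give (6S)-6-[(tert-butyldimethylsilyl)oxy]-3-ethynyl-2,4,4-trimethylcyclohex-2-en-1-ol F4 (both carbinol epimers). MnO2 in CH2Cl2 would oxidise this secondary allylic alcohol to the enone and come back to the route at 13.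

**Further compounds**
F1 | step 18 | (2Z,4E,6E,8E,10E,12E,14E,16E)-3-hydroxy-1-[(1R,4S)-4-hydroxy-1,2,2-trimethylcyclopentyl]-17-iodo-4,8,13-trimethyloctadeca-2,4,6,8,10,12,14,16-octaen-1-one | I/C(C)=C/C=C/C(C)=C/C=C/C=C(C)/C=C/C=C(C)/C(O)=C/C(=O)[C@]1(C)C[C@@H](O)CC1(C)C
F2 | step 15 | diethyl {(2E)-5-[(3S,4S)-3,4-dihydroxy-2,6,6-trimethylcyclohex-1-en-1-yl]-3-methylpent-2-en-4-yn-1-yl}phosphonate | CC1=C(C#C/C(C)=C/CP(=O)(OCC)OCC)C(C)(C)C[C@H](O)[C@H]1O
F3 | step 15 | ethyl (2E,4E,6E,8E,10E,12E,14E)-17-[(3S,4S)-3,4-dihydroxy-2,6,6-trimethylcyclohex-1-en-1-yl]-2,6,11,15-tetramethylheptadeca-2,4,6,8,10,12,14-heptaen-16-ynoate | CC1=C(C#C/C(C)=C/C=C/C(C)=C/C=C/C=C(C)/C=C/C=C(C)/C(=O)OCC)C(C)(C)C[C@H](O)[C@H]1O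
F4 | step 9 | (6S)-6-[(tert-butyldimethylsilyl)oxy]-3-ethynyl-2,4,4-trimethylcyclohex-2-en-1-ol, both C1 epimers | CC1=C(C#C)C(C)(C)C[C@H](O[Si](C)(C)C(C)(C)C)C1O
A1 | direct plan | (2E)-5-[(4R)-4-(tert-butyldimethylsilyloxy)-2,6,6-trimethylcyclohex-1-en-1-yl]-3-methylpent-2-en-4-yn-1-ol | CC1=C(C#C/C(C)=C/CO)C(C)(C)C[C@H](O[Si](C)(C)C(C)(C)C)C1
A2 | direct plan | (3S,5R,6R)-5,6-epoxide of the 3,11-diacetate of the C15 enyne diol, oxirane oxygen trans to the 3-acetoxy group | CC(=O)O[C@@H]1C[C@@]2(C)O[C@@]2(C#C/C(C)=C/COC(C)=O)C(C)(C)C1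
A3 | direct plan | (2E)-6-[(1R,4S)-4-acetoxy-1,2,2-trimethylcyclopentyl]-3-methyl-6-oxohex-2-en-4-yn-1-yl acetate | CC(=O)OC/C=C(C)/C#CC(=O)[C@]1(C)C[C@@H](OC(C)=O)CC1(C)C
A4 | direct plan | [(2E,4Z)-4-hydroxy-6-[(1R,4S)-4-hydroxy-1,2,2-trimethylcyclopentyl]-3-methyl-6-oxohexa-2,4-dien-1-yl]triphenylphosphonium bromide | [Br-].c1ccccc1[P+](c1ccccc1)(c1ccccc1)C/C=C(C)/C(O)=C/C(=O)[C@]1(C)C[C@@H](O)CC1(C)C
A5 | direct plan | all-E (3S,4S)-3,4-bis(tert-butyldimethylsilyloxy)-7,8-didehydro-12'-apo-β-caroten-12'-al | CC1=C(C#C/C(C)=C/C=C/C(C)=C/C=C/C=C(C)/C=O)C(C)(C)C[C@H](O[Si](C)(C)C(C)(C)C)[C@H]1O[Si](C)(C)C(C)(C)C
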